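**Retrosynthetic overview**
- The target comes from its O-benzyl ether by hydrogenolysis. That diol comes from an aryl bromide and a vinyl cyclic carbonate by hydroboration and B-alkyl Suzuki–Miyaura coupling (aryl–C1 bond), with the carbonate opened in the same pot.
- The cis vinyl cyclic carbonate comes from the tert-butyl carbonate of (R)-tetradec-1-en-5-ol by palladium-catalysed allylic C–H oxidation (C3–O bond; C3 configuration relayed from C5).
- (R)-Tetradec-1-en-5-ol comes from (S)-1,2-epoxy-5-hexene and octylmagnesium bromide (C6–C7 bond; C5 from the chiral pool). The octyl bromide comes from 1-octene and HBr.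
- The aryl bromide comes from catechol by mono-O-methylation, para-bromination and O-benzylation.
- Rings: the arene is bought. The only ring formed is the temporary 1,3-dioxan-2-one (step 7), which is opened again in step 8.

Assumption: (S)-1,2-epoxy-5-hexene is bought as the single enantiomer; C1–C14 denote the tetradecane chain of the target (C1 bears the aryl group), which is the (3S,5R) syn-diol.

**Step 1**
Reactants: 1 catechol (benzene-1,2-diol)
Product: 2 2-methoxyphenol (guaiacol)
Conditions: MeI (1.0 equiv), K2CO3 (1.0 equiv), acetone, reflux; catechol in 1.5-fold excess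
Reagents that add atoms: iodomethane, CI
Why: Williamson O-methylation of the catechol monoanion, where excess diol and one equivalent of base favour the mono-ether and leftover catechol is washed out with water.

**Step 2**
Reactants: 2 2-methoxyphenol
Product: 3 4-bromo-2-methoxyphenol
Conditions: NBS (1.0 equiv), MeCN, 0 °C to rt
Reagents that add atoms: N-bromosuccinimide, O=C1CCC(=O)N1Br
Why: Electrophilic aromatic bromination directed by the free OH (the stronger donor) to its para position, which gives the 1,2,4-pattern of the target.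

**Step 3**
Reactants: 3 4-bromo-2-methoxyphenol
Product: 4 1-(benzyloxy)-4-bromo-2-methoxybenzene
Conditions: BnBr, K2CO3, DMF, rt
Reagents that add atoms: benzyl bromide, BrCc1ccccc1
Why: Williamson benzylation masks the phenol through the borane and palladium steps and is removable by hydrogenolysis at the end.

**Step 4**
Reactants: 5 1-octene
Product: 6 1-bromooctane
Conditions: HBr (gas), dibenzoyl peroxide (2 mol%), hexane, 0 °C
Reagents that add atoms: hydrogen bromide, Br
Why: Peroxide-initiated radical-chain anti-Markovnikov hydrobromination of a terminal alkene gives the primary bromide.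

**Step 5**
Reactants: 6 1-bromooctane; 7 (S)-2-(but-3-en-1-yl)oxirane [(S)-1,2-epoxy-5-hexene]
Product: 9 (R)-tetradec-1-en-5-ol, via octylmagnesium bromide 8 (not isolated)
Conditions: Mg, THF, reflux; then CuI (10 mol%), 7, THF, −30 to 0 °C; H2O work-up
Reagents that add atoms: none
Why: Copper-catalysed SN2 opening of the terminal epoxide at its CH2 carbon by the Grignard reagent forms C6–C7 without touching the stereocentre, so the (S)-epoxide gives the (R)-alcohol (only the CIP priorities change).

**Step 6**
Reactants: 9 (R)-tetradec-1-en-5-ol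
Product: 10 tert-butyl (R)-tetradec-1-en-5-yl carbonate
Conditions: n-BuLi, THF, −78 °C; Boc2O, −78 °C to rt; H2O work-up
Reagents that add atoms: di-tert-butyl dicarbonate, CC(C)(C)OC(=O)OC(=O)OC(C)(C)C
Why: O-acylation of the lithium alkoxide with Boc2O installs the carbonate that serves as the internal oxygen nucleophile in step 7, with no change at C5.

**Step 7**
Reactants: 10 tert-butyl (R)-tetradec-1-en-5-yl carbonate
Product: 11 (4R,6R)-4-ethenyl-6-nonyl-1,3-dioxan-2-one (cis; C3–O syn to C5–O)
Conditions: Pd(OAc)2 (10 mol%), 1,2-bis(phenylsulfinyl)ethane (10 mol%), (BuO)2P(O)OH (50 mol%), 1,4-benzoquinone (1.5 equiv), 1,2-dichloroethane, 45 °C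
Reagents that add atoms: none
Why: Proposed new method: the Pd(OAc)2/bis-sulfoxide catalyst cleaves the allylic C3–H bond of the terminal alkene to give a π-allyl complex of divalent palladium (C1–C3), made electrophilic by benzoquinone coordination and the phosphate counter-ion; the carbonyl oxygen of the pendant tert-butyl carbonate attacks the internal terminus C3 through a six-membered chair-like transition state with the nonyl group and the allyl unit both equatorial, so the new C3–O bond is cis to C5–O (syn-1,3; 4R,6R); loss of the tert-butyl cation as isobutene gives the neutral cyclic carbonate and benzoquinone reoxidises zerovalent palladium; the closest known reaction types are the Pd/bis-sulfoxide allylic C–H oxidation of homoallylic N-Boc amines to oxazolidinones and of N-sulfonyl carbamates to syn-1,3-oxazinanones, and the iodonium-triggered cyclisation of homoallylic tert-butyl carbonates to cis-1,3-dioxan-2-ones, neither of which has been shown as a C–H oxidation of an O-Boc bis-homoallylic alcohol.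

**Step 8**
Reactants: 11 (4R,6R)-4-ethenyl-6-nonyl-1,3-dioxan-2-one; 4 1-(benzyloxy)-4-bromo-2-methoxybenzene
Product: 14 (3S,5R)-1-[4-(benzyloxy)-3-methoxyphenyl]tetradecane-3,5-diol, via B-alkyl-9-BBN adduct 12 (not isolated), via coupled cyclic carbonate 13 (not isolated)
Conditions: 9-BBN (1.2 equiv), THF, 0 °C to rt; then 4, Pd(dppf)Cl2 (5 mol%), 3 M aq K3PO4, DMF, 50 °C; then LiOH, MeOH/H2O, rt
Reagents that add atoms: none
Why: Anti-Markovnikov hydroboration of the vinyl group followed by B-alkyl Suzuki–Miyaura coupling (oxidative addition of the aryl bromide to zerovalent palladium, base-assisted transfer of the primary alkyl group, reductive elimination) forms the aryl–C1 bond, and hydroxide then saponifies the cyclic carbonate without touching either stereocentre.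

**Step 9**
Reactants: 14 (3S,5R)-1-[4-(benzyloxy)-3-methoxyphenyl]tetradecane-3,5-diol
Product: 15 (3S,5R)-1-(4-hydroxy-3-methoxyphenyl)tetradecane-3,5-diol
Conditions: H2 (1 atm), 10% Pd/C, EtOAc/EtOH, rt
Reagents that add atoms: none
Why: Hydrogenolysis of the benzyl aryl ether on Pd/C frees the phenol and leaves the secondary alcohols and their configurations unchanged.

**Compound list**
1 | catechol (benzene-1,2-diol) | Oc1ccccc1O | starting material
2 | 2-methoxyphenol (guaiacol) | COc1ccccc1O | intermediate
3 | 4-bromo-2-methoxyphenol | COc1cc(Br)ccc1O | intermediate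
4 | 1-(benzyloxy)-4-bromo-2-methoxybenzene | COc1cc(Br)ccc1OCc1ccccc1 | intermediate
5 | 1-octene | CCCCCCC=C | starting material
6 | 1-bromooctane | CCCCCCCCBr | intermediate
7 | (S)-2-(but-3-en-1-yl)oxirane | C=CCC[C@H]1CO1 | starting material
8 | octylmagnesium bromide | CCCCCCCC[Mg]Br | intermediate
9 | (R)-tetradec-1-en-5-ol | CCCCCCCCC[C@@H](O)CCC=C | intermediate
10 | tert-butyl (R)-tetradec-1-en-5-yl carbonate | CCCCCCCCC[C@@H](OC(=O)OC(C)(C)C)CCC=C | intermediate
11 | (4R,6R)-4-ethenyl-6-nonyl-1,3-dioxan-2-one | CCCCCCCCC[C@@H]1C[C@@H](OC(=O)O1)C=C | intermediate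
12 | 9-{2-[(4S,6R)-6-nonyl-2-oxo-1,3-dioxan-4-yl]ethyl}-9-borabicyclo[3.3.1]nonane | CCCCCCCCC[C@@H]1C[C@@H](OC(=O)O1)CCB1C2CCCC1CCC2 | intermediate
13 | (4S,6R)-4-{2-[4-(benzyloxy)-3-methoxyphenyl]ethyl}-6-nonyl-1,3-dioxan-2-one | CCCCCCCCC[C@@H]1C[C@@H](OC(=O)O1)CCc1ccc(OCc2ccccc2)c(OC)c1 | intermediate
14 | (3S,5R)-1-[4-(benzyloxy)-3-methoxyphenyl]tetradecane-3,5-diol | CCCCCCCCC[C@@H](O)C[C@@H](O)CCc1ccc(OCc2ccccc2)c(OC)c1 | intermediate
15 | (3S,5R)-1-(4-hydroxy-3-methoxyphenyl)tetradecane-3,5-diol | CCCCCCCCC[C@@H](O)C[C@@H](O)CCc1ccc(O)c(OC)c1 | target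

**Totals**
Total step count: 9. Longest linear sequence: 6 steps (steps 4, 5, 6, 7, 8, 9, from 1-octene); the catechol and epoxide branches each run 5 steps to the target.

**Steps most likely to fail**

Step 7 (proposed new method). The carbonate oxygen may be too weak a nucleophile for the π-allyl intermediate, giving allylic acetates, diene or a poor cis:trans ratio. The fallback uses only known chemistry; it sets out from 4, also uses 8, and comes back to the route at 14. Heck arylation of allyl alcohol with 4 (Pd(OAc)2, Bu4NCl, NaHCO3, DMF, 90 °C) gives 3-[4-(benzyloxy)-3-methoxyphenyl]propanal F1. Brown allylation with (+)-Ipc2B(allyl), the enantiomer made from (−)-α-pinene (Et2O, −78 °C, then NaOH/H2O2), gives (S)-1-[4-(benzyloxy)-3-methoxyphenyl]hex-5-en-3-ol F2. Treatment with n-BuLi and Boc2O gives tert-butyl (S)-1-[4-(benzyloxy)-3-methoxyphenyl]hex-5-en-3-yl carbonate F3. IBr in toluene at −85 °C closes the cis iodocarbonate (4S,6S)-4-{2-[4-(benzyloxy)-3-methoxyphenyl]ethyl}-6-(iodomethyl)-1,3-dioxan-2-one F4, which sets the 1,3-syn relationship. K2CO3 in MeOH converts it into the epoxy alcohol (S)-4-[4-(benzyloxy)-3-methoxyphenyl]-1-[(S)-oxiran-2-yl]butan-2-ol F5. CuI-catalysed opening of F5 at the epoxide CH2 with octylmagnesium bromide 8 (2.5 equiv, THF, −30 °C) gives 14, and step 9 follows.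

Step 8. The alkene must be fully hydroborated before palladium is added, because the vinyl carbonate would ionise with zerovalent palladium; the electron-rich aryl bromide may also couple slowly with competing protodeboronation. The fallback sets out from 11 and comes back at 13. Peroxide-initiated anti-Markovnikov addition of HBr to the vinyl group (hexane, 0 °C) gives (4R,6R)-4-(2-bromoethyl)-6-nonyl-1,3-dioxan-2-one F6. Nickel-catalysed reductive cross-electrophile coupling of F6 with 4 (NiI2, 4,4'-di-tert-butyl-2,2'-bipyridine, Zn powder, NaI, DMPU, 60 °C) forms the aryl–C1 bond without borane or aqueous base and gives 13. Compound 13 is then saponified with LiOH as in step 8 to give 14.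

Step 1. Mono- versus di-methylation of catechol is only statistically controlled and may give a poor yield. The fallback sets out from 1 and comes back at 2. Exhaustive methylation (excess MeI, K2CO3, acetone, reflux) gives 1,2-dimethoxybenzene F7. NaSEt in DMF at reflux then removes exactly one methyl group, because the phenoxide formed blocks the second cleavage, and acidic work-up gives 2.

**Further compounds**
F1 | step 7 | 3-[4-(benzyloxy)-3-methoxyphenyl]propanal | O=CCCc1ccc(OCc2ccccc2)c(OC)c1
F2 | step 7 | (S)-1-[4-(benzyloxy)-3-methoxyphenyl]hex-5-en-3-ol | C=CC[C@@H](O)CCc1ccc(OCc2ccccc2)c(OC)c1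
F3 | step 7 | tert-butyl (S)-1-[4-(benzyloxy)-3-methoxyphenyl]hex-5-en-3-yl carbonate | C=CC[C@@H](OC(=O)OC(C)(C)C)CCc1ccc(OCc2ccccc2)c(OC)c1
F4 | step 7 | (4S,6S)-4-{2-[4-(benzyloxy)-3-methoxyphenyl]ethyl}-6-(iodomethyl)-1,3-dioxan-2-one | IC[C@@H]1C[C@@H](OC(=O)O1)CCc1ccc(OCc2ccccc2)c(OC)c1
F5 | step 7 | (S)-4-[4-(benzyloxy)-3-methoxyphenyl]-1-[(S)-oxiran-2-yl]butan-2-ol | O[C@@H](CCc1ccc(OCc2ccccc2)c(OC)c1)C[C@H]1CO1
F6 | step 8 | (4R,6R)-4-(2-bromoethyl)-6-nonyl-1,3-dioxan-2-one | CCCCCCCCC[C@@H]1C[C@@H](OC(=O)O1)CCBr
F7 | step 1 | 1,2-dimethoxybenzene | COc1ccccc1OC
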